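In a one-step world a flask is read by one count, the half-lives of its starting material that fit into the time, and I begin there although these flasks fork.

| setting | north-east | west | grey | amber |
|---|---|---|---|---|
| starting material | 0.028 M | 0.044 M | 0.020 M | 0.020 M |
| temperature | 38 °C | 54 °C | 50 °C | 40 °C |
| remark | run made earlier | run made earlier |  |  |
| time |  |  | 15 min | 15 min |

| run | time / min | intermediate A / % | intermediate B / % | side product A / % | target / % | starting material / % |
|---|---|---|---|---|---|---|
| north-east | 1.00 | 9 | 6 | 61 | 0 | 24 |
| north-east | 1.50 | 4 | 10 | 78 | 0 | 9 |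
| north-east | 2.50 | 4 | 6 | 82 | 0 | 3 |
| north-east | 4.00 | 0 | 10 | 88 | 5 | 0 |
| north-east | 8.00 | 2 | 9 | 87 | 5 | 0 |
| north-east | 12.0 | 2 | 10 | 85 | 5 | 0 |
| west | 1.00 | 0 | 9 | 86 | 0 | 2 |
| west | 2.00 | 0 | 7 | 88 | 4 | 2 |
| west | 3.00 | 1 | 7 | 90 | 0 | 0 |
| west | 4.00 | 0 | 4 | 91 | 2 | 1 |
| west | 5.00 | 0 | 6 | 83 | 8 | 0 |
| west | 6.00 | 1 | 3 | 90 | 8 | 0 |

(standard deviation of a reading: 2 percentage points)



* which of these there is most of at the end, counted by the starting material in it, grey (intermediate B / intermediate A / target / side product A)
* which of these there is most of at the end, counted by the starting material in it, amber (intermediate B / intermediate A / target / side product A)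
* final amount of the leader among these, as a percentage of the starting material charged, in grey
* final amount of the leader among these, as a percentage of the starting material charged, in amber

The first rung I can read is the fall of starting material. In the north-east run 24 % stands at 1.00 min, which gives a rate constant of 1.43 min⁻¹, and the reading at 1.50 min gives 1.61 min⁻¹, so I take the fall as first order, with a half-life of 0.486 min that does not contain [starting material]. That half-life is far shorter than the 15 min allowed, and dividing gives 30.9, the turnover count, meaning time over half-life of starting material. I reckon it at 38 °C, colder than grey and amber, and the north-east run already read 0 % after 8.23 turnovers, so I expect the fork to close early in both flasks.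

The next rung is what the fork leaves. Side product A, read late, averages 86.7 % at 38 °C and 88.0 % at 54 °C, a gap inside a scatter of 2 percentage points, so I commit to about these figures for amber and grey. That leaves 13.3 % for the rest together, and side product A, at more than that, leads however this is divided. The last rung I can read lies inside that remainder: in the north-east run intermediate B, which I read as its resting state, stands at 10 % at 4.00 min and at 10 % at 12.0 min, more than the 2 % of intermediate A at that last time.

The forecast names side product A in grey at 86 % (81 % to 90 %) and side product A in amber at 85 % (80 % to 89 %), a little below my figures, “with some allowance for a lower value”.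

Grey ends at 88.1 % of side product A and amber at 86.5 % of side product A.

    starting material → intermediate A (k = 0.00468 s⁻¹, Ea = 82.0 kJ mol⁻¹)
    intermediate A ⇌ intermediate B (K = 7.40, k = 0.0208 s⁻¹, Ea = 90.0 kJ mol⁻¹, ΔH = −4.00 kJ mol⁻¹)
    intermediate A → intermediate C (k = 0.00491 s⁻¹, Ea = 92.0 kJ mol⁻¹)
    intermediate C ⇌ intermediate D (K = 1.30, k = 0.00305 s⁻¹, Ea = 91.0 kJ mol⁻¹, ΔH = −21.0 kJ mol⁻¹)
    intermediate C → target (k = 0.00992 s⁻¹, Ea = 92.0 kJ mol⁻¹)
    intermediate D → side product A (k = 0.0188 s⁻¹, Ea = 89.0 kJ mol⁻¹)
    starting material → side product A (k = 0.0271 s⁻¹, Ea = 86.0 kJ mol⁻¹)
    starting material + target → side product B (k = 0.718 M⁻¹ s⁻¹, Ea = 57.0 kJ mol⁻¹)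
    (constants at 40 °C)

Amber still holds 7.25 % of intermediate B beside 4.91 % of target at 15.0 min. On the count with the north-east half-life, 15.4 turnovers have passed at 7.50 min, and amber holds 0 % of starting material there. The neighbour flask, grey with [starting material] cut to 0.012 M, counts the same 30.9 on the north-east half-life, which I took as free of concentration, and it ends with 0 % of starting material and 88.1 % of side product A.

Readings and results are calculated with constants of no real substance, and the scatter is random.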